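**Retrosynthetic overview**
1. The dihydropyranone (C) ring is closed last. Breaking O1–C2 gives an acyclic (R)-β-hydroxy ketone on a fully substituted, symmetric A ring, and SN2 closure inverts R to S.
2. Both ArCH2–C6/C8 bonds come from an acylphloroglucinol plus two o-quinone methides, photogenerated from 2-hydroxybenzyl alcohol.
3. The A-ring–C4(=O) bond comes from a photo-Fries acyl shift of a phloroglucinol mono-ester.
4. The ester comes from phloroglucinol and (R)-3-hydroxy-3-phenylpropanoic acid, which supplies the only stereocentre.
5. Ring order: all four benzene rings are bought, and the C ring is the only ring formed.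

Assumption: the target is (2S), as the SMILES reads, and the (R)-hydroxy acid is bought as a catalogue item at ≥98% ee.

**Step 1**
Reactants: 1, (R)-3-hydroxy-3-phenylpropanoic acid; 2, phloroglucinol (benzene-1,3,5-triol, anhydrous, 4 equiv)
Product: 3, 3,5-dihydroxyphenyl (R)-3-hydroxy-3-phenylpropanoate (mono-ester, free carbinol)
Conditions: EDC·HCl (1.1 equiv), DMAP (0.1 equiv), THF/DMF 9:1, slow addition of 1, 0 °C → rt; aqueous wash removes excess 2
Reagents that add atoms: phloroglucinol (2), Oc1cc(O)cc(O)c1
Why: This is a Steglich esterification in which the large excess of the symmetric triol favours mono-acylation and outcompetes the hindered secondary carbinol of 1, and the stereocentre is not involved.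

**Step 2**
Reactants: 3, 3,5-dihydroxyphenyl (R)-3-hydroxy-3-phenylpropanoate
Product: 4, (R)-3-hydroxy-3-phenyl-1-(2,4,6-trihydroxyphenyl)propan-1-one
Conditions: hν 254 nm (low-pressure Hg, FEP flow reactor), degassed MeCN (10 mM), 20 °C
Reagents that add atoms: none
Why: This is a photo-Fries rearrangement in which ArO–C(O) homolysis gives a caged aryloxyl/acyl radical pair that recombines at a ring carbon; both ortho positions and the para position give the same 2,4,6-trihydroxyphenyl ketone, so no regioisomers can form. The carbinol carbon is β to the radical centre and untouched, decarbonylation to a primary radical is too slow to compete, and the chelated product deactivates itself by excited-state proton transfer.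

**Step 3**
Reactants: 4, (R)-3-hydroxy-3-phenyl-1-(2,4,6-trihydroxyphenyl)propan-1-one; 5, 2-hydroxybenzyl alcohol (salicyl alcohol, 6 equiv in 3 portions)
Product: 6, (R)-3-hydroxy-3-phenyl-1-[2,4,6-trihydroxy-3,5-bis(2-hydroxybenzyl)phenyl]propan-1-one
Conditions: hν 275 nm (UV-LED, recirculating FEP flow loop), MeCN/20 mM Na phosphate pH 7.5 (1:1), 5 mM in 4, Ar, 15 °C; then pH 5, EtOAc
Reagents that add atoms: 2-hydroxybenzyl alcohol (5), OCc1ccccc1O (two equivalents incorporated, each losing H2O)
Why: Proposed new method: excitation of 5 makes its phenol strongly acidic, and water-relayed excited-state proton transfer with loss of the benzylic OH gives the parent o-quinone methide (C=C1C=CC=CC1=O, transient); at pH 7.5 ketone 4 (pKa about 7.5–8) is largely its 4-phenolate, which is the strongest carbon nucleophile present and adds 1,4 through C3 and then C5 with re-aromatisation of both rings, and whose main UV band is expected to shift from about 287 to about 325 nm, opening a window at 275 nm for un-ionised 5; attack by water or oxygen nucleophiles only regenerates 5 or gives equally photolabile 2-hydroxybenzyl ethers, so the C–C adduct 6, with no free ring position left, should be the main sink, and the remote carbinol is untouched; the closest known reaction types are the photodehydration of o-hydroxybenzyl alcohols with trapping by water, amines, thiols or enol ethers, and the thermal Lewis-acid o-hydroxybenzylation of phloroglucinols, whereas the photochemical version has not been used for double C–H benzylation of an acylphloroglucinol.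

**Step 4**
Reactants: 6, (R)-3-hydroxy-3-phenyl-1-[2,4,6-trihydroxy-3,5-bis(2-hydroxybenzyl)phenyl]propan-1-one
Product: 7, (S)-dichamanetin [(2S)-5,7-dihydroxy-6,8-bis(2-hydroxybenzyl)-2-phenylchroman-4-one]
Conditions: PPh3 (1.3 equiv), DIAD (1.25 equiv, slow addition), THF (10 mM), −15 → 0 °C
Reagents that add atoms: none
Why: This is an intramolecular Mitsunobu etherification (6-exo-tet SN2 on the oxyphosphonium) that inverts the purchased (R)-carbinol to (2S). The two ortho phenols are equivalent and give the same product, the salicyl phenols could only close 10-membered rings, and the acidic phenols buffer the betaine against elimination, so the flavanone stereocentre never sees light, acid or base.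

**Compound list**
1 | (R)-3-hydroxy-3-phenylpropanoic acid | O=C(O)C[C@@H](O)c1ccccc1 | starting material
2 | phloroglucinol | Oc1cc(O)cc(O)c1 | starting material
3 | 3,5-dihydroxyphenyl (R)-3-hydroxy-3-phenylpropanoate | O=C(C[C@@H](O)c1ccccc1)Oc1cc(O)cc(O)c1 | intermediate
4 | (R)-3-hydroxy-3-phenyl-1-(2,4,6-trihydroxyphenyl)propan-1-one | O=C(C[C@@H](O)c1ccccc1)c1c(O)cc(O)cc1O | intermediate
5 | 2-hydroxybenzyl alcohol | OCc1ccccc1O | starting material
6 | (R)-3-hydroxy-3-phenyl-1-[2,4,6-trihydroxy-3,5-bis(2-hydroxybenzyl)phenyl]propan-1-one | O=C(C[C@@H](O)c1ccccc1)c1c(O)c(Cc2ccccc2O)c(O)c(Cc2ccccc2O)c1O | intermediate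
7 | (S)-dichamanetin | O=C1C[C@@H](c2ccccc2)Oc2c(Cc3ccccc3O)c(O)c(Cc3ccccc3O)c(O)c21 | target

**Total step count:** 4. **Longest linear sequence:** 4 (1 → 3 → 4 → 6 → 7).

**Steps most likely to fail**
1. **Step 3 (proposed new step).**
   - Risks: inner-filter absorption by 4 and 6, quinone methide self-oligomerisation, stalling at the mono-benzyl stage, and photodegradation of the phenolate.
   - Fallback (known chemistry): reorder the route. Cyclise 4 first by the Mitsunobu reaction to (S)-pinocembrin. Then install both groups in the ground state with 5 and ZnCl2 in hot dioxane, the established Friedel–Crafts o-hydroxybenzylation of this flavanone. Recycle the mono-adducts and check ee by chiral HPLC.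
2. **Step 4.**
   - Risk: elimination of the β-oxyphosphonium ketone to the chalcone, which recloses to racemic 7 and erodes ee.
   - Fallback: change the bond order. Form the C2–O bond first by intermolecular Mitsunobu reaction of 2 with ethyl (R)-3-hydroxy-3-phenylpropanoate, where elimination gives only inert ethyl cinnamate. Then saponify and close the C4–C4a bond by intramolecular Friedel–Crafts acylation (TFAA) to (S)-pinocembrin, and benzylate last.
3. **Step 2.**
   - Risks: low conversion because product 4 absorbs strongly, and out-of-cage escape giving back 2.
   - Fallback: build the aryl ketone by polar chemistry. Convert 1 to its O-TBS Weinreb amide and add 2-lithio-1,3,5-tris(methoxymethoxy)benzene (n-BuLi ortho-lithiation). Then remove the MOM and TBS groups with mild acid to give 4.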